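**Plan**

- Retrosynthetic cuts, in order: the C3–aroyl and C5–geranyl bonds (lithiation chemistry on the finished core), the C7 side-chain C–C bond (from a C7 methylidene), the ring bond C5–C6 (palladium-catalysed allylic alkylation), and the C1–C8 bond (Claisen rearrangement).
- Forward: the ring C1–C2–C3–C4–C5–C9 comes from phloroglucinol and is held at the dihydro level while C1 receives prenyl and, by [3,3] shift, a CMe2–C(=CH2)–CH2OAc arm. Closing C5–C6 then forms the ring C1–C8–C7–C6–C5–C9 and with it the bicyclo[3.3.1]nonane; geranyl, the C7 prenyl group and the aroyl group follow.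
- Enabling feature: the cyclohexane-1,3,5-trione precursor has a mirror plane through C1 and C4, so C3 and C5 are enantiotopic. C5 lies 1,3 to C1 across C9, within reach of the three-carbon arm C8–C7–C6 on C1.
- Stereochemistry: C1 and C5 are set together, absolutely, by a chiral palladium catalyst that selects C5 over C3 in an achiral substrate. C7 is set by exo-face hydroboration of the methylidene (prenyl endo, syn to the C2–C4 bridge). The E-alkene comes with geranyl bromide.

Key step: step 10

Remark: the target is a β-triketone enol drawn as its C4-hydroxy/C2-oxo tautomer. Atoms are numbered on the bicyclo[3.3.1]nonane with C1 (prenyl) next to C8 (CMe2) and C5 (geranyl) next to C6; the given configuration corresponds to (1S,5S,7S), C7 prenyl endo.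

**Route**

Step 1
Reactants: 1 diethyl 2-(propan-2-ylidene)propanedioate
Product: 2 2-(propan-2-ylidene)propane-1,3-diol
Conditions: iBu2AlH (4.4 equiv), CH2Cl2, −78 → 0 °C; aq. potassium sodium tartrate
Reagents that add atoms: none
Why: iBu2AlH reduces both conjugated esters by 1,2-addition to the allylic diol, the tetrasubstituted alkene resisting conjugate reduction (ester-to-alcohol reduction).

Step 2
Reactants: 2 2-(propan-2-ylidene)propane-1,3-diol
Product: 3 2-(hydroxymethyl)-3-methylbut-2-en-1-yl acetate
Conditions: vinyl acetate, immobilised Candida antarctica lipase B, THF, 25 °C, stopped at mono-acylation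
Reagents that add atoms: vinyl acetate, C=COC(C)=O
Why: The lipase acylates one of the two equivalent primary hydroxyls, and the transfer is irreversible because the released vinyl alcohol tautomerises to acetaldehyde (enzymatic mono-acylation of a symmetric 1,3-diol).

Step 3
Reactants: 4 phloroglucinol (benzene-1,3,5-triol)
Product: 5 5-hydroxycyclohexane-1,3-dione (dihydrophloroglucinol; exists as the enol)
Conditions: NaBH4, H2O, 25 °C; then HCl to pH 3
Reagents that add atoms: none
Why: In water phloroglucinol reacts through its keto tautomer, borohydride reduces one carbonyl, and the vinylogous-acid anion formed resists further reduction (partial carbonyl reduction).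

Step 4
Reactants: 5 5-hydroxycyclohexane-1,3-dione
Product: 7 5-[(tert-butyldimethylsilyl)oxy]cyclohexane-1,3-dione, via bis-silyl enol ether 6 (not isolated)
Conditions: TBSCl (2.5 equiv), imidazole, DMF, 25 °C; then aq. citric acid, THF, 0 °C
Reagents that add atoms: tert-butyldimethylsilyl chloride, CC(C)(C)[Si](C)(C)Cl
Why: Both the alcohol and the acidic enol are silylated, and the vinylogous silyl ester, far more labile than the secondary silyl ether, is hydrolysed selectively on mild acidic work-up (silyl protection).

Step 5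
Reactants: 7 5-[(tert-butyldimethylsilyl)oxy]cyclohexane-1,3-dione; 8 1-bromo-3-methylbut-2-ene (prenyl bromide)
Product: 9 5-[(tert-butyldimethylsilyl)oxy]-2-(3-methylbut-2-en-1-yl)cyclohexane-1,3-dione (exists as the enol)
Conditions: KOH (1 equiv), H2O–1,4-dioxane, 0 → 25 °C
Reagents that add atoms: none
Why: The potassium enolate of a cyclic 1,3-dione is alkylated at carbon by the soft allylic bromide in aqueous medium, where hydrogen bonding shields the enolate oxygens (C-alkylation of a cyclic 1,3-diketone).

Step 6
Reactants: 9 5-[(tert-butyldimethylsilyl)oxy]-2-(3-methylbut-2-en-1-yl)cyclohexane-1,3-dione; 3 2-(hydroxymethyl)-3-methylbut-2-en-1-yl acetate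
Product: 10 2-[({5-[(tert-butyldimethylsilyl)oxy]-2-(3-methylbut-2-en-1-yl)-3-oxocyclohex-1-en-1-yl}oxy)methyl]-3-methylbut-2-en-1-yl acetate (racemic)
Conditions: PPh3, DIAD, THF, 0 → 25 °C
Reagents that add atoms: none
Why: The acidic enol of 9 is the pronucleophile and is O-alkylated by the activated primary allylic alcohol, C-alkylation being blocked by the prenyl group; the two carbonyls of 9 are equivalent, so a single racemic vinylogous ester should form, whose one stereocentre is erased in step 9 (Mitsunobu etherification).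

Step 7
Reactants: 10 the allyl vinylogous ester from step 6
Product: 11 3-{4-[(tert-butyldimethylsilyl)oxy]-1-(3-methylbut-2-en-1-yl)-2,6-dioxocyclohexyl}-3-methyl-2-methylidenebutyl acetate (cis and trans isomers, both achiral)
Conditions: o-xylene, 160 °C (sealed tube), BHT (cat.)
Reagents that add atoms: none
Why: The allyl vinyl ether unit undergoes a [3,3] shift through a chair transition state that forms the C1–C8 bond between two fully substituted carbons and turns the tetrasubstituted alkene into the 2-substituted allylic acetate; C4 stays at the alcohol level so that the ring can neither aromatise nor offer a C5=C9 enol for a second shift, and both diastereomers converge in step 9 (Claisen rearrangement).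

Step 8
Reactants: 11 the silyl ether from step 7
Product: 12 3-[4-hydroxy-1-(3-methylbut-2-en-1-yl)-2,6-dioxocyclohexyl]-3-methyl-2-methylidenebutyl acetate
Conditions: HF·pyridine, THF, 0 → 25 °C
Reagents that add atoms: none
Why: Buffered fluoride cleaves the secondary silyl ether and should leave the allylic acetate and the β-hydroxy ketone intact (desilylation).

Step 9
Reactants: 12 the hydroxy dione from step 8
Product: 13 3-methyl-3-[1-(3-methylbut-2-en-1-yl)-2,4,6-trioxocyclohexyl]-2-methylidenebutyl acetate (achiral; enol tautomers)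
Conditions: Dess–Martin periodinane, NaHCO3, CH2Cl2, 0 °C; used at once
Reagents that add atoms: none
Why: The periodinane oxidises the secondary alcohol under neutral conditions to the trione, which enolises to the mirror-symmetric vinylogous acid; it is kept cold and used directly because a [3,3] shift of the tertiary allyl arm from C1 to C5 would aromatise it (alcohol oxidation).

Step 10
Reactants: 13 the achiral trione allylic acetate
Product: 14 (1R,5S)-4-hydroxy-8,8-dimethyl-1-(3-methylbut-2-en-1-yl)-7-methylidenebicyclo[3.3.1]non-3-ene-2,9-dione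
Conditions: Pd2(dba)3·CHCl3 (2.5 mol%), trans-N,N'-(cyclohexane-1,2-diyl)bis[2-(diphenylphosphino)benzamide] (7.5 mol%) of the handedness that delivers (1R,5S)-14, Et3N (1.2 equiv), CH2Cl2, 0 °C
Reagents that add atoms: none
Why: Proposed new method: the zerovalent palladium catalyst ionises the allylic acetate to a 2-substituted π-allylpalladium cation whose two CH2 termini are equivalent and whose faces interconvert quickly, and the triethylammonium enolate of the trione attacks one terminus through C5 on the side away from palladium (Tsuji–Trost allylic alkylation), leaving the C7 methylidene. The closest known reaction types are the asymmetric allylic alkylation of cyclic β-dicarbonyl carbon nucleophiles with this ligand family and the racemic palladium-catalysed allylic annulation of dearomatised acylphloroglucinols to bicyclo[3.3.1]nonanes; new here is that the chiral ligand must choose between two enantiotopic nucleophilic carbons of one enolate. The ring C1–C8–C7–C6–C5–C9 closes by a formal 6-exo-tet attack on C6, which completes the bicyclo[3.3.1]nonane, the gem-dimethyl group at C8 favouring the folded arm. C1 and C5 become stereocentres in the same event, C5 by the new bond and C1 because its two ring arms now differ, and since the three-carbon bridge can only span the ring cis, the single choice of C5 over C3, made in the chiral pocket of the ligand around the allyl–enolate ion pair, fixes both, absolute configuration included. The step needs C- over O-alkylation and must outrun the thermal [3,3] shift of the arm: O-allyl enol ethers are re-ionised by palladium and drain into the C-alkylated ketone, whose bridgehead C5–H can no longer enolise, the intramolecular attack should be fast at 0 °C, and one calibration run settles the choice of ligand enantiomer.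

Step 11
Reactants: 14 the bicyclic trione enol
Product: 15 (1R,5S)-4-methoxy-8,8-dimethyl-1-(3-methylbut-2-en-1-yl)-7-methylidenebicyclo[3.3.1]non-3-ene-2,9-dione
Conditions: (MeO)2SO2, K2CO3, acetone, 25 °C
Reagents that add atoms: dimethyl sulfate, COS(=O)(=O)OC
Why: The enolised β-diketone is O-methylated at the less hindered oxygen, the one on C4 remote from the quaternary C1, which masks the acidic enol for the two lithiation steps; any C2-methoxy isomer is removed by chromatography (O-alkylation of a cyclic β-diketone).

Step 12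
Reactants: 15 the methyl enol ether; 16 geranyl bromide, (2E)-1-bromo-3,7-dimethylocta-2,6-diene
Product: 18 (1R,5S)-5-[(2E)-3,7-dimethylocta-2,6-dien-1-yl]-4-methoxy-8,8-dimethyl-1-(3-methylbut-2-en-1-yl)-7-methylidenebicyclo[3.3.1]non-3-ene-2,9-dione, via bridgehead lithium compound 17 (not isolated)
Conditions: LiN(iPr)2 (LDA), THF, −78 °C; then 16, −78 → 0 °C
Reagents that add atoms: none
Why: LDA removes the only bridgehead hydrogen, at C5 next to the C9 ketone, and the bridgehead lithium compound is alkylated by geranyl bromide with retention, since the bridge allows no inversion (bridgehead lithiation–alkylation of a bicyclo[3.3.1]nonane-2,4,9-trione enol ether).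

Step 13
Reactants: 18 the C5-geranyl methylidene compound; 19 1-bromo-2-methylprop-1-ene
Product: 21 (1R,5S,7S)-5-[(2E)-3,7-dimethylocta-2,6-dien-1-yl]-4-methoxy-8,8-dimethyl-1,7-bis(3-methylbut-2-en-1-yl)bicyclo[3.3.1]non-3-ene-2,9-dione (C7 prenyl endo), via alkylborane 20 (not isolated)
Conditions: 9-BBN, THF, 0 → 25 °C; then 19, Pd(dppf)Cl2 (5 mol%), aq. K3PO4, DMF, 25 → 50 °C
Reagents that add atoms: 9-borabicyclo[3.3.1]nonane (9-BBN), B1C2CCCC1CCC2 (its atoms stay only in intermediate 20)
Why: 9-BBN adds only to the 1,1-disubstituted methylidene, boron to the CH2 and hydrogen to C7 from the exo face turned away from the C2–C3–C4 bridge, so the CH2B group and then the prenyl group should come out endo, the hindered ketones and trisubstituted alkenes reacting more slowly; B-alkyl coupling with the vinyl bromide completes the prenyl group (hydroboration, then Suzuki–Miyaura coupling).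

Step 14
Reactants: 22 3-acetoxybenzoic acid
Product: 23 3-acetoxybenzoyl chloride
Conditions: (COCl)2, DMF (cat.), CH2Cl2, 0 → 25 °C
Reagents that add atoms: oxalyl chloride, O=C(Cl)C(Cl)=O
Why: Oxalyl chloride with catalytic DMF converts the acid into its chloride through the chloroiminium reagent without touching the aryl acetate (acid chloride formation).

Step 15
Reactants: 21 the fully alkylated methyl enol ether; 23 3-acetoxybenzoyl chloride
Product: 25 3-{[(1S,5S,7S)-5-[(2E)-3,7-dimethylocta-2,6-dien-1-yl]-4-methoxy-8,8-dimethyl-1,7-bis(3-methylbut-2-en-1-yl)-2,9-dioxobicyclo[3.3.1]non-3-en-3-yl]carbonyl}phenyl acetate, via C3-lithium compound 24 (not isolated)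
Conditions: lithium 2,2,6,6-tetramethylpiperidide (LiTMP), THF, −78 °C; then 23, −78 → 0 °C
Reagents that add atoms: none
Why: LiTMP deprotonates the vinylic C3–H between the C2 carbonyl and the C4 methoxy group, and the vinyllithium is acylated at the acid chloride, which reacts much faster than the aryl acetate (vinylic lithiation and C-acylation of a vinylogous ester).

Step 16
Reactants: 25 the protected target
Product: 26 (1S,5S,7S)-5-[(2E)-3,7-dimethylocta-2,6-dien-1-yl]-4-hydroxy-3-(3-hydroxybenzoyl)-8,8-dimethyl-1,7-bis(3-methylbut-2-en-1-yl)bicyclo[3.3.1]non-3-ene-2,9-dione (CNP0236890.1)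
Conditions: LiOH, H2O–1,4-dioxane, 90 °C; then dilute HCl, 0 °C
Reagents that add atoms: lithium hydroxide in water, [Li+].[OH-] (the hydroxide oxygen becomes the C4 enol oxygen)
Why: Hydroxide adds to C4 and expels methoxide and also saponifies the aryl acetate, freeing the β-triketone enol and the phenol without touching any stereocentre (addition–elimination on a vinylogous ester and ester hydrolysis).

**Compound list**

1 | diethyl 2-(propan-2-ylidene)propanedioate | CCOC(=O)C(=C(C)C)C(=O)OCC | starting material
2 | 2-(propan-2-ylidene)propane-1,3-diol | CC(C)=C(CO)CO | intermediate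
3 | 2-(hydroxymethyl)-3-methylbut-2-en-1-yl acetate | CC(C)=C(CO)COC(C)=O | intermediate
4 | phloroglucinol | Oc1cc(O)cc(O)c1 | starting material
5 | 5-hydroxycyclohexane-1,3-dione | O=C1CC(O)CC(=O)C1 | intermediate
6 | 3,5-bis[(tert-butyldimethylsilyl)oxy]cyclohex-2-en-1-one (racemic) | CC(C)(C)[Si](C)(C)OC1CC(=O)C=C(O[Si](C)(C)C(C)(C)C)C1 | intermediate (not isolated)
7 | 5-[(tert-butyldimethylsilyl)oxy]cyclohexane-1,3-dione | CC(C)(C)[Si](C)(C)OC1CC(=O)CC(=O)C1 | intermediate
8 | 1-bromo-3-methylbut-2-ene | CC(C)=CCBr | starting material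
9 | 5-[(tert-butyldimethylsilyl)oxy]-2-(3-methylbut-2-en-1-yl)cyclohexane-1,3-dione | CC(C)=CCC1C(=O)CC(O[Si](C)(C)C(C)(C)C)CC1=O | intermediate
10 | 2-[({5-[(tert-butyldimethylsilyl)oxy]-2-(3-methylbut-2-en-1-yl)-3-oxocyclohex-1-en-1-yl}oxy)methyl]-3-methylbut-2-en-1-yl acetate (racemic) | CC(C)=CCC1=C(OCC(COC(C)=O)=C(C)C)CC(O[Si](C)(C)C(C)(C)C)CC1=O | intermediate
11 | 3-{4-[(tert-butyldimethylsilyl)oxy]-1-(3-methylbut-2-en-1-yl)-2,6-dioxocyclohexyl}-3-methyl-2-methylidenebutyl acetate (cis and trans, both achiral) | CC(C)=CCC1(C(C)(C)C(=C)COC(C)=O)C(=O)CC(O[Si](C)(C)C(C)(C)C)CC1=O | intermediate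
12 | 3-[4-hydroxy-1-(3-methylbut-2-en-1-yl)-2,6-dioxocyclohexyl]-3-methyl-2-methylidenebutyl acetate | CC(C)=CCC1(C(C)(C)C(=C)COC(C)=O)C(=O)CC(O)CC1=O | intermediate
13 | 3-methyl-3-[1-(3-methylbut-2-en-1-yl)-2,4,6-trioxocyclohexyl]-2-methylidenebutyl acetate (achiral) | CC(C)=CCC1(C(C)(C)C(=C)COC(C)=O)C(=O)CC(=O)CC1=O | intermediate
14 | (1R,5S)-4-hydroxy-8,8-dimethyl-1-(3-methylbut-2-en-1-yl)-7-methylidenebicyclo[3.3.1]non-3-ene-2,9-dione | [C@H]12CC(=C)C(C)(C)[C@](CC=C(C)C)(C(=O)C=C1O)C2=O | intermediate
15 | (1R,5S)-4-methoxy-8,8-dimethyl-1-(3-methylbut-2-en-1-yl)-7-methylidenebicyclo[3.3.1]non-3-ene-2,9-dione | [C@H]12CC(=C)C(C)(C)[C@](CC=C(C)C)(C(=O)C=C1OC)C2=O | intermediate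
16 | (2E)-1-bromo-3,7-dimethylocta-2,6-diene (geranyl bromide) | CC(C)=CCC/C(C)=C/CBr | starting material
17 | C5 bridgehead lithium derivative of 15 | [Li][C@]12CC(=C)C(C)(C)[C@](CC=C(C)C)(C(=O)C=C1OC)C2=O | intermediate (not isolated)
18 | (1R,5S)-5-[(2E)-3,7-dimethylocta-2,6-dien-1-yl]-4-methoxy-8,8-dimethyl-1-(3-methylbut-2-en-1-yl)-7-methylidenebicyclo[3.3.1]non-3-ene-2,9-dione | CC(C)=CCC/C(C)=C/C[C@]12CC(=C)C(C)(C)[C@](CC=C(C)C)(C(=O)C=C1OC)C2=O | intermediate
19 | 1-bromo-2-methylprop-1-ene | CC(C)=CBr | starting material
20 | (1R,5S,7S)-7-[(9-borabicyclo[3.3.1]nonan-9-yl)methyl] derivative of 18 (CH2B endo) | CC(C)=CCC/C(C)=C/C[C@]12C[C@H](CB3C4CCCC3CCC4)C(C)(C)[C@](CC=C(C)C)(C(=O)C=C1OC)C2=O | intermediate (not isolated)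
21 | (1R,5S,7S)-5-[(2E)-3,7-dimethylocta-2,6-dien-1-yl]-4-methoxy-8,8-dimethyl-1,7-bis(3-methylbut-2-en-1-yl)bicyclo[3.3.1]non-3-ene-2,9-dione | CC(C)=CCC/C(C)=C/C[C@]12C[C@H](CC=C(C)C)C(C)(C)[C@](CC=C(C)C)(C(=O)C=C1OC)C2=O | intermediate
22 | 3-acetoxybenzoic acid | CC(=O)Oc1cccc(c1)C(O)=O | starting material
23 | 3-acetoxybenzoyl chloride | CC(=O)Oc1cccc(c1)C(Cl)=O | intermediate
24 | C3-lithium derivative of 21 | CC(C)=CCC/C(C)=C/C[C@]12C[C@H](CC=C(C)C)C(C)(C)[C@](CC=C(C)C)(C(=O)C([Li])=C1OC)C2=O | intermediate (not isolated)
25 | 3-{[(1S,5S,7S)-5-[(2E)-3,7-dimethylocta-2,6-dien-1-yl]-4-methoxy-8,8-dimethyl-1,7-bis(3-methylbut-2-en-1-yl)-2,9-dioxobicyclo[3.3.1]non-3-en-3-yl]carbonyl}phenyl acetate | CC(C)=CCC/C(C)=C/C[C@]12C[C@H](CC=C(C)C)C(C)(C)[C@](CC=C(C)C)(C(=O)C(C(=O)c3cccc(OC(C)=O)c3)=C1OC)C2=O | intermediate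
26 | (1S,5S,7S)-5-[(2E)-3,7-dimethylocta-2,6-dien-1-yl]-4-hydroxy-3-(3-hydroxybenzoyl)-8,8-dimethyl-1,7-bis(3-methylbut-2-en-1-yl)bicyclo[3.3.1]non-3-ene-2,9-dione | CC(C)=CCC/C(C)=C/C[C@]12C[C@H](CC=C(C)C)C(C)(C)[C@](CC=C(C)C)(C(=O)C(C(=O)c3cccc(O)c3)=C1O)C2=O | target

**Step count and risks**

Total step count: 16. Longest linear sequence: 13 steps (steps 3 to 13, 15 and 16).

Steps most likely to fail:

1. Step 10 (Proposed new method). The ligand may discriminate poorly between the two enantiotopic enolate carbons, so that the bicycle forms with low enantiomeric purity. The fallback uses known chemistry, sets out from 13 and comes back at 18. Cyclisation of 13 with the achiral catalyst Pd(PPh3)4 and Et3N in THF should give the racemic bicyclic trione F1. O-Methylation as in step 11 then gives the racemic methyl enol ether F2. Bridgehead lithiation of F2 at −78 °C with about half an equivalent of the chiral bis-lithium amide of N,N'-bis(1-phenylethyl)-1,2-diphenylethane-1,2-diamine (all four stereocentres of like configuration; one enantiomer, whichever gives 17) is a kinetic resolution. The (1R,5S)-enantiomer is lithiated to 17 and trapped with 16 to give 18, and the unreacted (1S,5R)-methyl enol ether F3 is separated by chromatography.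

2. Step 7. The [3,3] shift has to join two fully substituted carbons; it may stall, divert into a [1,3] shift, or be overtaken by loss of silanol with aromatisation. The fallback sets out from 7 and comes back at 11, running two less congested [3,3] shifts in the opposite order. Mitsunobu etherification of 7 with 3 gives the enol ether F4. Heating F4 moves the allyl unit onto the still unsubstituted C1, and enolisation of the resulting 2-substituted dione F5 makes that shift irreversible. O-Allylation of F5 (allyl bromide, K2CO3, DMF) gives the allyl enol ether F6, whose Claisen rearrangement forms an unhindered C1–CH2 bond and gives the 2-allyl dione F7. Cross-metathesis of F7 with 2-methylbut-2-ene ((H2IMes)(PCy3)Cl2Ru=CHPh, second-generation Grubbs catalyst) turns allyl into prenyl and gives 11.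

3. Step 13. The borane may reduce a ring carbonyl, add with poor facial selectivity next to the gem-dimethyl group, or the neopentyl-type alkylborane may transmetallate slowly. The fallback sets out from 18 and comes back at 21 without a hydride reagent. Rhodium-catalysed hydroformylation of the methylidene group (Rh(acac)(CO)2, tris(2,4-di-tert-butylphenyl) phosphite, CO/H2, toluene) should give the linear product, with hydrogen delivered to C7 from the same exo face, as the endo aldehyde F8. Wittig olefination of F8 with isopropylidenetriphenylphosphorane then gives 21.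

**Further compounds**

F1 | step 10 | racemic 4-hydroxy-8,8-dimethyl-1-(3-methylbut-2-en-1-yl)-7-methylidenebicyclo[3.3.1]non-3-ene-2,9-dione | C12CC(=C)C(C)(C)C(CC=C(C)C)(C(=O)C=C1O)C2=O
F2 | step 10 | racemic 4-methoxy-8,8-dimethyl-1-(3-methylbut-2-en-1-yl)-7-methylidenebicyclo[3.3.1]non-3-ene-2,9-dione | C12CC(=C)C(C)(C)C(CC=C(C)C)(C(=O)C=C1OC)C2=O
F3 | step 10 | (1S,5R)-4-methoxy-8,8-dimethyl-1-(3-methylbut-2-en-1-yl)-7-methylidenebicyclo[3.3.1]non-3-ene-2,9-dione (enantiomer of 15) | [C@@H]12CC(=C)C(C)(C)[C@@](CC=C(C)C)(C(=O)C=C1OC)C2=O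
F4 | step 7 | 2-[({5-[(tert-butyldimethylsilyl)oxy]-3-oxocyclohex-1-en-1-yl}oxy)methyl]-3-methylbut-2-en-1-yl acetate (racemic) | CC(C)=C(COC(C)=O)COC1=CC(=O)CC(O[Si](C)(C)C(C)(C)C)C1
F5 | step 7 | 3-{4-[(tert-butyldimethylsilyl)oxy]-2,6-dioxocyclohexyl}-3-methyl-2-methylidenebutyl acetate | CC(=O)OCC(=C)C(C)(C)C1C(=O)CC(O[Si](C)(C)C(C)(C)C)CC1=O
F6 | step 7 | 3-{4-[(tert-butyldimethylsilyl)oxy]-6-oxo-2-(prop-2-en-1-yloxy)cyclohex-1-en-1-yl}-3-methyl-2-methylidenebutyl acetate (racemic) | C=CCOC1=C(C(C)(C)C(=C)COC(C)=O)C(=O)CC(O[Si](C)(C)C(C)(C)C)C1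
F7 | step 7 | 3-{4-[(tert-butyldimethylsilyl)oxy]-2,6-dioxo-1-(prop-2-en-1-yl)cyclohexyl}-3-methyl-2-methylidenebutyl acetate | C=CCC1(C(C)(C)C(=C)COC(C)=O)C(=O)CC(O[Si](C)(C)C(C)(C)C)CC1=O
F8 | step 13 | (1R,5S,7R)-5-[(2E)-3,7-dimethylocta-2,6-dien-1-yl]-4-methoxy-8,8-dimethyl-1-(3-methylbut-2-en-1-yl)-7-(2-oxoethyl)bicyclo[3.3.1]non-3-ene-2,9-dione (side chain endo) | CC(C)=CCC/C(C)=C/C[C@]12C[C@H](CC=O)C(C)(C)[C@](CC=C(C)C)(C(=O)C=C1OC)C2=O
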